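## Retrosynthetic overview

1. Target ⇒ desilylation, esterification of C4–OH and ester → CH2OH; the oxirane comes from a catalyst-controlled Shi epoxidation of C5=C6, and C4–OH from a CBS reduction of a macrocyclic cross-conjugated dienone.
2. Eleven-membered carbocycle ⇒ intramolecular Horner–Wadsworth–Emmons (HWE) reaction at C2=C3; C5=C6 ⇒ chemoselective Wittig reaction with an ylide–phosphonate linchpin; C9=C10 ⇒ E-selective HWE reaction.
3. Quaternary C1 ⇒ amine-catalysed enantioselective conjugate addition of a formyl-radical equivalent (1,3-dioxolan-2-yl) to a geranial-type enal (key step, proposed new method).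
4. Side-chain carbinol ⇒ Shi epoxidation of geranyl acetate (first stereocentre) and epoxide → allylic silyl ether isomerisation.
5. Ring order: the carbocycle is closed first, the oxirane second.

Assumption: ring compounds are named with the locants C1 (quaternary carbon), C2=C3, C4 (O-bearing), C5 (methyl-bearing), C6, C7, C8, C9 (bears the one-carbon substituent), C10, C11 rather than lowest-locant numbering; TBSO = tert-butyldimethylsilyloxy; both enantiomers of the Shi ketone, of diphenylprolinol trimethylsilyl ether and of Me-CBS are bought.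

## Route

Step 1
Reactants: 1 geranyl acetate
Product: 2 (2E)-5-[(2R)-3,3-dimethyloxiran-2-yl]-3-methylpent-2-en-1-yl acetate
Conditions: D-fructose-derived Shi ketone (0.3 equiv), Oxone (2KHSO5·KHSO4·K2SO4), K2CO3, Bu4NHSO4, MeCN–CH2(OMe)2/aq. Na2B4O7 buffer (pH 10.5), 0 °C
Reagents that add atoms: Oxone, active component potassium peroxymonosulfate KHSO5, [K+].[O-]S(=O)(=O)OO
Why: Shi asymmetric epoxidation; the chiral dioxirane attacks the electron-rich distal trisubstituted alkene (the 2,3-alkene is deactivated by the allylic acetate) through a spiro transition state, which sets the R epoxide carbon.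

Step 2
Reactants: 2 (2E)-5-[(2R)-3,3-dimethyloxiran-2-yl]-3-methylpent-2-en-1-yl acetate
Product: 3 (2E,6R)-6-(TBSO)-3,7-dimethylocta-2,7-dien-1-yl acetate
Conditions: TBSOTf, 2,6-lutidine, CH2Cl2, −78 → −20 °C
Reagents that add atoms: tert-butyldimethylsilyl trifluoromethanesulfonate, CC(C)(C)[Si](C)(C)OS(=O)(=O)C(F)(F)F
Why: Silyl-triflate-promoted epoxide-to-allylic-silyl-ether isomerisation (Noyori type); the silylated oxirane opens at the tertiary carbon and loses a methyl proton, so the secondary C–O bond is untouched and the R centre is retained.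

Step 3
Reactants: 3 (2E,6R)-6-(TBSO)-3,7-dimethylocta-2,7-dien-1-yl acetate
Product: 4 (2E,6R)-6-(TBSO)-3,7-dimethylocta-2,7-dien-1-ol
Conditions: K2CO3 (cat.), MeOH, 0 → 23 °C
Reagents that add atoms: none
Why: Base-catalysed transesterification (methanolysis) removes the acetate and leaves the silyl ether and both alkenes untouched.

Step 4
Reactants: 4 (2E,6R)-6-(TBSO)-3,7-dimethylocta-2,7-dien-1-ol
Product: 5 (2E,6R)-6-(TBSO)-3,7-dimethylocta-2,7-dienal
Conditions: PhI(OAc)2, TEMPO (10 mol%), CH2Cl2, 23 °C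
Reagents that add atoms: none
Why: TEMPO/PhI(OAc)2 oxidation of the primary allylic alcohol stops at the enal and keeps the E geometry.

Step 5
Reactants: 5 (2E,6R)-6-(TBSO)-3,7-dimethylocta-2,7-dienal; 6 1,3-dioxolane
Product: 8 (3S,6R)-6-(TBSO)-3-(1,3-dioxolan-2-yl)-3,7-dimethyloct-7-enal, via iminium benzoate 7 (not isolated)
Conditions: (R)-α,α-diphenylprolinol trimethylsilyl ether (20 mol%), PhCO2H (20 mol%), t-BuON=NOt-Bu (2 × 5 mol%), 6 as solvent, H2O (2 equiv), 30 °C, dark, degassed; aq. NaHCO3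
Reagents that add atoms: none
Why: Proposed new method: enantioselective iminium-ion trapping of a formyl-radical equivalent in a thermally initiated chain — t-BuO• from the hyponitrite abstracts H from 6, the nucleophilic 1,3-dioxolan-2-yl radical adds to the β-carbon of E-iminium 7 on the face anti to the CPh2OSiMe3 group (this fixes 3S; the free β,β-disubstituted enal is a far poorer radical acceptor, so the racemic background is slow, and without light the E geometry is not scrambled), the electrophilic enamine radical cation then abstracts H from 6 in a polarity-matched chain-carrying step, and hydrolysis releases 8 and the amine; the closest known reaction types are the amine-catalysed iminium-ion trapping of photogenerated radicals that builds quaternary carbons on cyclic enones and the peroxide-initiated chain addition of 1,3-dioxolane to enones.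

Step 6
Reactants: 9 triethyl phosphonoacetate; 10 2-(2-bromoethyl)-1,3-dioxolane
Product: 11 ethyl 2-(diethoxyphosphoryl)-4-(1,3-dioxolan-2-yl)butanoate (racemic)
Conditions: NaH, DMSO, 23 → 60 °C
Reagents that add atoms: none
Why: SN2 C-alkylation of the sodium phosphonoacetate with a primary bromide gives the α-substituted HWE reagent; its stereocentre is lost in the next step.

Step 7
Reactants: 8 (3S,6R)-6-(TBSO)-3-(1,3-dioxolan-2-yl)-3,7-dimethyloct-7-enal; 11 ethyl 2-(diethoxyphosphoryl)-4-(1,3-dioxolan-2-yl)butanoate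
Product: 12 ethyl (2E,5S,8R)-8-(TBSO)-5-(1,3-dioxolan-2-yl)-2-[2-(1,3-dioxolan-2-yl)ethyl]-5,9-dimethyldeca-2,9-dienoate
Conditions: 11, MeMgBr, THF, 0 °C; then 8, 65 °C
Reagents that add atoms: none
Why: Horner–Wadsworth–Emmons olefination with the magnesium phosphonate is under thermodynamic control and gives the E-trisubstituted enoate (ester trans to the CH2 of the aldehyde partner), which is the ring-cis geometry needed at C9=C10; the minor Z isomer is removed by chromatography.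

Step 8
Reactants: 12 ethyl (2E,5S,8R)-8-(TBSO)-5-(1,3-dioxolan-2-yl)-2-[2-(1,3-dioxolan-2-yl)ethyl]-5,9-dimethyldeca-2,9-dienoate
Product: 13 ethyl (2E,5S,8R)-8-(TBSO)-5-formyl-5,9-dimethyl-2-(3-oxopropyl)deca-2,9-dienoate
Conditions: PPTS, acetone–H2O (9:1), 56 °C
Reagents that add atoms: water, O
Why: Acid-catalysed acetal hydrolysis frees both aldehydes, while PPTS leaves the secondary silyl ether and the enoate intact.

Step 9
Reactants: 14 ethyltriphenylphosphonium bromide; 15 chloroacetyl chloride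
Product: 17 1-chloro-3-(triphenylphosphoranylidene)butan-2-one, via ethylidenetriphenylphosphorane 16 (not isolated)
Conditions: 14 (2 equiv), NaN(SiMe3)2 (2 equiv), THF, 0 °C; then 15 (1 equiv), −78 → 23 °C
Reagents that add atoms: none
Why: Bestmann acylation of a non-stabilised ylide with an acid chloride, the second equivalent of 16 acting as base (transylidation), gives the stabilised α-methyl keto ylide.

Step 10
Reactants: 17 1-chloro-3-(triphenylphosphoranylidene)butan-2-one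
Product: 18 dimethyl [2-oxo-3-(triphenylphosphoranylidene)butyl]phosphonate
Conditions: P(OMe)3, toluene, 110 °C
Reagents that add atoms: trimethyl phosphite, COP(OC)OC
Why: Michaelis–Arbuzov reaction; the ylide-deactivated carbonyl suppresses the Perkow pathway, as for the known des-methyl ylide–phosphonate reagent.

Step 11
Reactants: 13 ethyl (2E,5S,8R)-8-(TBSO)-5-formyl-5,9-dimethyl-2-(3-oxopropyl)deca-2,9-dienoate; 18 dimethyl [2-oxo-3-(triphenylphosphoranylidene)butyl]phosphonate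
Product: 19 ethyl (2E,5S,8R)-8-(TBSO)-2-[(3E)-6-(dimethoxyphosphoryl)-4-methyl-5-oxohex-3-en-1-yl]-5-formyl-5,9-dimethyldeca-2,9-dienoate
Conditions: toluene, 80 °C
Reagents that add atoms: none
Why: Chemoselective Wittig olefination; the stabilised α-branched keto ylide reacts with the unhindered CH2CH2CHO and not with the aldehyde on the quaternary carbon, and gives the E-trisubstituted enone, while the phosphonate stays dormant without base.

Step 12
Reactants: 19 ethyl (2E,5S,8R)-8-(TBSO)-2-[(3E)-6-(dimethoxyphosphoryl)-4-methyl-5-oxohex-3-en-1-yl]-5-formyl-5,9-dimethyldeca-2,9-dienoate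
Product: 20 ethyl (1S,2E,5E,9E)-1-[(3R)-3-(TBSO)-4-methylpent-4-en-1-yl]-1,5-dimethyl-4-oxocycloundeca-2,5,9-triene-9-carboxylate
Conditions: LiCl, DBU, MeCN, 1 mM (syringe pump), 23 → 45 °C
Reagents that add atoms: none
Why: Intramolecular Horner–Wadsworth–Emmons macrocyclisation (Masamune–Roush conditions) under high dilution closes the eleven-membered ring as the E-disubstituted enone; the aldehyde cannot enolise and the ring already holds two sp2 units.

Step 13
Reactants: 20 ethyl (1S,2E,5E,9E)-1-[(3R)-3-(TBSO)-4-methylpent-4-en-1-yl]-1,5-dimethyl-4-oxocycloundeca-2,5,9-triene-9-carboxylate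
Product: 21 ethyl (1S,2E,4R,5E,9E)-4-hydroxy-1-[(3R)-3-(TBSO)-4-methylpent-4-en-1-yl]-1,5-dimethylcycloundeca-2,5,9-triene-9-carboxylate
Conditions: (S)-Me-CBS oxazaborolidine (0.5 equiv), catecholborane, toluene, −78 °C
Reagents that add atoms: none
Why: Corey–Bakshi–Shibata reduction; the α-methylated alkenyl arm (C5) acts as the large group, so the S catalyst delivers hydride to give the 4R allylic alcohol, and catecholborane avoids hydroboration and 1,4-reduction.

Step 14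
Reactants: 21 ethyl (1S,2E,4R,5E,9E)-4-hydroxy-1-[(3R)-3-(TBSO)-4-methylpent-4-en-1-yl]-1,5-dimethylcycloundeca-2,5,9-triene-9-carboxylate
Product: 22 ethyl (1S,2E,4R,5S,6S,9E)-5,6-epoxy-4-hydroxy-1-[(3R)-3-(TBSO)-4-methylpent-4-en-1-yl]-1,5-dimethylcycloundeca-2,9-diene-9-carboxylate
Conditions: L-fructose-derived (enantiomeric) Shi ketone (0.4 equiv), Oxone (2KHSO5·KHSO4·K2SO4, 1.4 equiv KHSO5), K2CO3, Bu4NHSO4, MeCN–CH2(OMe)2/aq. Na2B4O7 buffer (pH 10.5), 0 °C
Reagents that add atoms: Oxone, active component potassium peroxymonosulfate KHSO5, [K+].[O-]S(=O)(=O)OO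
Why: Shi epoxidation under catalyst control on the only electron-rich trisubstituted alkene (the C9=C10 alkene is a deactivated enoate) gives the trans-5,6-epoxide that is threo to C4–OH, the relationship a hydroxyl-directed epoxidation would not give.

Step 15
Reactants: 22 ethyl (1S,2E,4R,5S,6S,9E)-5,6-epoxy-4-hydroxy-1-[(3R)-3-(TBSO)-4-methylpent-4-en-1-yl]-1,5-dimethylcycloundeca-2,9-diene-9-carboxylate
Product: 23 (1S,2E,4R,5S,6S,9E)-5,6-epoxy-9-(hydroxymethyl)-1-[(3R)-3-(TBSO)-4-methylpent-4-en-1-yl]-1,5-dimethylcycloundeca-2,9-dien-4-ol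
Conditions: i-Bu2AlH, CH2Cl2, −78 °C; aq. KNaC4H4O6
Reagents that add atoms: none
Why: DIBAL-H reduces the conjugated ester to the primary allylic alcohol at −78 °C, where the hindered trisubstituted epoxide is not opened.

Step 16
Reactants: 23 (1S,2E,4R,5S,6S,9E)-5,6-epoxy-9-(hydroxymethyl)-1-[(3R)-3-(TBSO)-4-methylpent-4-en-1-yl]-1,5-dimethylcycloundeca-2,9-dien-4-ol; 24 3-methylbut-2-enoic acid
Product: 26 (1S,2E,4R,5R,6S,9E)-5,6-epoxy-9-[(TBSO)methyl]-1-[(3R)-3-(TBSO)-4-methylpent-4-en-1-yl]-1,5-dimethylcycloundeca-2,9-dien-4-yl 3-methylbut-2-enoate, via primary silyl ether 25 (not isolated)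
Conditions: TBSCl (1.05 equiv), imidazole, CH2Cl2, 0 °C; then 24, DCC, DMAP, 23 °C
Reagents that add atoms: tert-butyldimethylsilyl chloride, CC(C)(C)[Si](C)(C)Cl
Why: Selective silylation of the primary allylic alcohol followed in the same flask by Steglich esterification of the remaining hindered secondary alcohol; no stereocentre is touched (the C5 descriptor changes from S to R only because the CIP rank of C4 changes on acylation).

Step 17
Reactants: 26 (1S,2E,4R,5R,6S,9E)-5,6-epoxy-9-[(TBSO)methyl]-1-[(3R)-3-(TBSO)-4-methylpent-4-en-1-yl]-1,5-dimethylcycloundeca-2,9-dien-4-yl 3-methylbut-2-enoate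
Product: 27 (1S,2E,4R,5R,6S,9E)-5,6-epoxy-1-[(3R)-3-hydroxy-4-methylpent-4-en-1-yl]-9-(hydroxymethyl)-1,5-dimethylcycloundeca-2,9-dien-4-yl 3-methylbut-2-enoate (CNP0309478.2)
Conditions: Bu4NF, AcOH, THF, 0 → 23 °C
Reagents that add atoms: none
Why: Fluoride-mediated desilylation buffered with acetic acid removes both silyl ethers without acyl migration or epoxide opening.

## Compound list

1 | geranyl acetate, (2E)-3,7-dimethylocta-2,6-dien-1-yl acetate | CC(C)=CCC/C(C)=C/COC(C)=O | starting material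
2 | (2E)-5-[(2R)-3,3-dimethyloxiran-2-yl]-3-methylpent-2-en-1-yl acetate | CC1(C)O[C@@H]1CC/C(C)=C/COC(C)=O | intermediate
3 | (2E,6R)-6-(TBSO)-3,7-dimethylocta-2,7-dien-1-yl acetate | C=C(C)[C@H](O[Si](C)(C)C(C)(C)C)CC/C(C)=C/COC(C)=O | intermediate
4 | (2E,6R)-6-(TBSO)-3,7-dimethylocta-2,7-dien-1-ol | C=C(C)[C@H](O[Si](C)(C)C(C)(C)C)CC/C(C)=C/CO | intermediate
5 | (2E,6R)-6-(TBSO)-3,7-dimethylocta-2,7-dienal | C=C(C)[C@H](O[Si](C)(C)C(C)(C)C)CC/C(C)=C/C=O | intermediate
6 | 1,3-dioxolane | C1COCO1 | starting material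
7 | E-iminium benzoate from 5 and (R)-2-[diphenyl(trimethylsilyloxy)methyl]pyrrolidine (not isolated) | C=C(C)[C@H](O[Si](C)(C)C(C)(C)C)CC/C(C)=C/C=[N+]1\CCC[C@@H]1C(c1ccccc1)(c1ccccc1)O[Si](C)(C)C.[O-]C(=O)c1ccccc1 | intermediate
8 | (3S,6R)-6-(TBSO)-3-(1,3-dioxolan-2-yl)-3,7-dimethyloct-7-enal | C=C(C)[C@H](O[Si](C)(C)C(C)(C)C)CC[C@](CC=O)(C)C1OCCO1 | intermediate
9 | triethyl phosphonoacetate | CCOC(=O)CP(=O)(OCC)OCC | starting material
10 | 2-(2-bromoethyl)-1,3-dioxolane | BrCCC1OCCO1 | starting material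
11 | ethyl 2-(diethoxyphosphoryl)-4-(1,3-dioxolan-2-yl)butanoate (racemic) | CCOC(=O)C(CCC1OCCO1)P(=O)(OCC)OCC | intermediate
12 | ethyl (2E,5S,8R)-8-(TBSO)-5-(1,3-dioxolan-2-yl)-2-[2-(1,3-dioxolan-2-yl)ethyl]-5,9-dimethyldeca-2,9-dienoate | C=C(C)[C@H](O[Si](C)(C)C(C)(C)C)CC[C@](C)(C1OCCO1)C/C=C(\CCC1OCCO1)C(=O)OCC | intermediate
13 | ethyl (2E,5S,8R)-8-(TBSO)-5-formyl-5,9-dimethyl-2-(3-oxopropyl)deca-2,9-dienoate | C=C(C)[C@H](O[Si](C)(C)C(C)(C)C)CC[C@](C)(C=O)C/C=C(\CCC=O)C(=O)OCC | intermediate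
14 | ethyltriphenylphosphonium bromide | CC[P+](c1ccccc1)(c1ccccc1)c1ccccc1.[Br-] | starting material
15 | chloroacetyl chloride | O=C(Cl)CCl | starting material
16 | ethylidenetriphenylphosphorane (not isolated) | CC=P(c1ccccc1)(c1ccccc1)c1ccccc1 | intermediate
17 | 1-chloro-3-(triphenylphosphoranylidene)butan-2-one | O=C(CCl)C(C)=P(c1ccccc1)(c1ccccc1)c1ccccc1 | intermediate
18 | dimethyl [2-oxo-3-(triphenylphosphoranylidene)butyl]phosphonate | COP(=O)(OC)CC(=O)C(C)=P(c1ccccc1)(c1ccccc1)c1ccccc1 | intermediate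
19 | ethyl (2E,5S,8R)-8-(TBSO)-2-[(3E)-6-(dimethoxyphosphoryl)-4-methyl-5-oxohex-3-en-1-yl]-5-formyl-5,9-dimethyldeca-2,9-dienoate | C=C(C)[C@H](O[Si](C)(C)C(C)(C)C)CC[C@](C)(C=O)C/C=C(\CC/C=C(\C)C(=O)CP(=O)(OC)OC)C(=O)OCC | intermediate
20 | ethyl (1S,2E,5E,9E)-1-[(3R)-3-(TBSO)-4-methylpent-4-en-1-yl]-1,5-dimethyl-4-oxocycloundeca-2,5,9-triene-9-carboxylate | C=C(C)[C@H](O[Si](C)(C)C(C)(C)C)CC[C@]1(C)/C=C/C(=O)/C(C)=C/CC/C(C(=O)OCC)=C\C1 | intermediate
21 | ethyl (1S,2E,4R,5E,9E)-4-hydroxy-1-[(3R)-3-(TBSO)-4-methylpent-4-en-1-yl]-1,5-dimethylcycloundeca-2,5,9-triene-9-carboxylate | C=C(C)[C@H](O[Si](C)(C)C(C)(C)C)CC[C@]1(C)/C=C/[C@@H](O)/C(C)=C/CC/C(C(=O)OCC)=C\C1 | intermediate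
22 | ethyl (1S,2E,4R,5S,6S,9E)-5,6-epoxy-4-hydroxy-1-[(3R)-3-(TBSO)-4-methylpent-4-en-1-yl]-1,5-dimethylcycloundeca-2,9-diene-9-carboxylate | C=C(C)[C@H](O[Si](C)(C)C(C)(C)C)CC[C@]1(C)/C=C/[C@@H](O)[C@]2(C)O[C@H]2CC/C(C(=O)OCC)=C\C1 | intermediate
23 | (1S,2E,4R,5S,6S,9E)-5,6-epoxy-9-(hydroxymethyl)-1-[(3R)-3-(TBSO)-4-methylpent-4-en-1-yl]-1,5-dimethylcycloundeca-2,9-dien-4-ol | C=C(C)[C@H](O[Si](C)(C)C(C)(C)C)CC[C@]1(C)/C=C/[C@@H](O)[C@]2(C)O[C@H]2CC/C(CO)=C\C1 | intermediate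
24 | 3-methylbut-2-enoic acid | CC(C)=CC(=O)O | starting material
25 | (1S,2E,4R,5S,6S,9E)-5,6-epoxy-9-[(TBSO)methyl]-1-[(3R)-3-(TBSO)-4-methylpent-4-en-1-yl]-1,5-dimethylcycloundeca-2,9-dien-4-ol (not isolated) | C=C(C)[C@H](O[Si](C)(C)C(C)(C)C)CC[C@]1(C)/C=C/[C@@H](O)[C@]2(C)O[C@H]2CC/C(CO[Si](C)(C)C(C)(C)C)=C\C1 | intermediate
26 | (1S,2E,4R,5R,6S,9E)-5,6-epoxy-9-[(TBSO)methyl]-1-[(3R)-3-(TBSO)-4-methylpent-4-en-1-yl]-1,5-dimethylcycloundeca-2,9-dien-4-yl 3-methylbut-2-enoate | C=C(C)[C@H](O[Si](C)(C)C(C)(C)C)CC[C@]1(C)/C=C/[C@@H](OC(=O)C=C(C)C)[C@]2(C)O[C@H]2CC/C(CO[Si](C)(C)C(C)(C)C)=C\C1 | intermediate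
27 | (1S,2E,4R,5R,6S,9E)-5,6-epoxy-1-[(3R)-3-hydroxy-4-methylpent-4-en-1-yl]-9-(hydroxymethyl)-1,5-dimethylcycloundeca-2,9-dien-4-yl 3-methylbut-2-enoate | C=C(C)[C@H](O)CC[C@]1(C)/C=C/[C@@H](OC(=O)C=C(C)C)[C@]2(C)O[C@H]2CC/C(CO)=C\C1 | target

## Step count and risk

Total step count: 17 (14 on the main line, 1 for phosphonate 11, 2 for linchpin 18).
Longest linear sequence: 14 steps (steps 1–5, 7, 8, 11–17) from geranyl acetate.

Three steps most likely to fail:

Step 5 (proposed new method). The chain may be short, the free enal may compete as radical acceptor and erode the ee, and abstraction from C4 of dioxolane may give regioisomers. Fallback with known chemistry, setting out from 5 and coming back at 13: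
- Hayashi-type iminium Michael addition of nitromethane to 5 with the same (R)-diphenylprolinol silyl ether (PhCO2H, MeOH, 23 °C; known for β,β-disubstituted enals) gives the nitro aldehyde (3S,6R)-6-(TBSO)-3,7-dimethyl-3-(nitromethyl)oct-7-enal F1.
- HWE reaction of F1 with 2.2 equiv of the sodium salt of 11 (NaH, THF; one equivalent is used up as base by the nitro group) gives the nitro enoate ethyl (2E,5S,8R)-8-(TBSO)-2-[2-(1,3-dioxolan-2-yl)ethyl]-5,9-dimethyl-5-(nitromethyl)deca-2,9-dienoate F2.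
- Nef reaction (NaOMe, MeOH, then aqueous TiCl3 buffered with NH4OAc) gives the mono-acetal aldehyde ethyl (2E,5S,8R)-8-(TBSO)-2-[2-(1,3-dioxolan-2-yl)ethyl]-5-formyl-5,9-dimethyldeca-2,9-dienoate F3.
- PPTS in acetone–H2O then gives 13.

Step 12 (closure of the eleven-membered ring). Medium-ring strain and the hindered aldehyde may favour dimers. Fallback that closes the same bond by an aldol condensation, setting out from 13 and coming back at 20:
- Chemoselective Wittig reaction of 13 with 3-(triphenylphosphoranylidene)butan-2-one F4 (made from 3-chlorobutan-2-one and PPh3, then aqueous NaOH) gives the methyl enone aldehyde ethyl (2E,5S,8R)-8-(TBSO)-5-formyl-5,9-dimethyl-2-[(3E)-4-methyl-5-oxohex-3-en-1-yl]deca-2,9-dienoate F5.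
- Kinetic enolisation of the methyl ketone (LiN(SiMe3)2, THF, −78 °C, 1 mM) and intramolecular aldol addition to the non-enolisable aldehyde gives the ring aldol ethyl (1S,5E,9E)-2-hydroxy-1-[(3R)-3-(TBSO)-4-methylpent-4-en-1-yl]-1,5-dimethyl-4-oxocycloundeca-5,9-diene-9-carboxylate F6 (mixture at C2).
- Dehydration (MsCl, Et3N, then DBU) gives 20.

Step 14 (Shi epoxidation on the macrocycle). The ring may expose only one alkene face and override the catalyst, or the isopropenyl group may compete. Fallback through the erythro series and inversion, setting out from 20 and coming back at 26: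
- Reduction of 20 with (R)-Me-CBS and catecholborane gives the 4S alcohol ethyl (1S,2E,4S,5E,9E)-4-hydroxy-1-[(3R)-3-(TBSO)-4-methylpent-4-en-1-yl]-1,5-dimethylcycloundeca-2,5,9-triene-9-carboxylate F7.
- Sharpless epoxidation (Ti(O-i-Pr)4, L-(+)-diisopropyl tartrate, t-BuOOH, 4 Å sieves, CH2Cl2, −20 °C; matched, erythro-selective) gives ethyl (1S,2E,4S,5S,6S,9E)-5,6-epoxy-4-hydroxy-1-[(3R)-3-(TBSO)-4-methylpent-4-en-1-yl]-1,5-dimethylcycloundeca-2,9-diene-9-carboxylate F8.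
- i-Bu2AlH (CH2Cl2, −78 °C) gives the diol (1S,2E,4S,5S,6S,9E)-5,6-epoxy-9-(hydroxymethyl)-1-[(3R)-3-(TBSO)-4-methylpent-4-en-1-yl]-1,5-dimethylcycloundeca-2,9-dien-4-ol F9.
- TBSCl and imidazole give the primary silyl ether (1S,2E,4S,5S,6S,9E)-5,6-epoxy-9-[(TBSO)methyl]-1-[(3R)-3-(TBSO)-4-methylpent-4-en-1-yl]-1,5-dimethylcycloundeca-2,9-dien-4-ol F10.
- Mitsunobu esterification with 24 (PPh3, DIAD, toluene) inverts C4 and gives 26.

## Further compounds

F1 | step 5 | (3S,6R)-6-(TBSO)-3,7-dimethyl-3-(nitromethyl)oct-7-enal | C=C(C)[C@H](O[Si](C)(C)C(C)(C)C)CC[C@](CC=O)(C)C[N+](=O)[O-]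
F2 | step 5 | ethyl (2E,5S,8R)-8-(TBSO)-2-[2-(1,3-dioxolan-2-yl)ethyl]-5,9-dimethyl-5-(nitromethyl)deca-2,9-dienoate | C=C(C)[C@H](O[Si](C)(C)C(C)(C)C)CC[C@](C)(C[N+](=O)[O-])C/C=C(\CCC1OCCO1)C(=O)OCC
F3 | step 5 | ethyl (2E,5S,8R)-8-(TBSO)-2-[2-(1,3-dioxolan-2-yl)ethyl]-5-formyl-5,9-dimethyldeca-2,9-dienoate | C=C(C)[C@H](O[Si](C)(C)C(C)(C)C)CC[C@](C)(C=O)C/C=C(\CCC1OCCO1)C(=O)OCC
F4 | step 12 | 3-(triphenylphosphoranylidene)butan-2-one | CC(=O)C(C)=P(c1ccccc1)(c1ccccc1)c1ccccc1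
F5 | step 12 | ethyl (2E,5S,8R)-8-(TBSO)-5-formyl-5,9-dimethyl-2-[(3E)-4-methyl-5-oxohex-3-en-1-yl]deca-2,9-dienoate | C=C(C)[C@H](O[Si](C)(C)C(C)(C)C)CC[C@](C)(C=O)C/C=C(\CC/C=C(\C)C(C)=O)C(=O)OCC
F6 | step 12 | ethyl (1S,5E,9E)-2-hydroxy-1-[(3R)-3-(TBSO)-4-methylpent-4-en-1-yl]-1,5-dimethyl-4-oxocycloundeca-5,9-diene-9-carboxylate (mixture at C2) | C=C(C)[C@H](O[Si](C)(C)C(C)(C)C)CC[C@]1(C)C(O)CC(=O)/C(C)=C/CC/C(C(=O)OCC)=C\C1
F7 | step 14 | ethyl (1S,2E,4S,5E,9E)-4-hydroxy-1-[(3R)-3-(TBSO)-4-methylpent-4-en-1-yl]-1,5-dimethylcycloundeca-2,5,9-triene-9-carboxylate | C=C(C)[C@H](O[Si](C)(C)C(C)(C)C)CC[C@]1(C)/C=C/[C@H](O)/C(C)=C/CC/C(C(=O)OCC)=C\C1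
F8 | step 14 | ethyl (1S,2E,4S,5S,6S,9E)-5,6-epoxy-4-hydroxy-1-[(3R)-3-(TBSO)-4-methylpent-4-en-1-yl]-1,5-dimethylcycloundeca-2,9-diene-9-carboxylate | C=C(C)[C@H](O[Si](C)(C)C(C)(C)C)CC[C@]1(C)/C=C/[C@H](O)[C@]2(C)O[C@H]2CC/C(C(=O)OCC)=C\C1
F9 | step 14 | (1S,2E,4S,5S,6S,9E)-5,6-epoxy-9-(hydroxymethyl)-1-[(3R)-3-(TBSO)-4-methylpent-4-en-1-yl]-1,5-dimethylcycloundeca-2,9-dien-4-ol | C=C(C)[C@H](O[Si](C)(C)C(C)(C)C)CC[C@]1(C)/C=C/[C@H](O)[C@]2(C)O[C@H]2CC/C(CO)=C\C1
F10 | step 14 | (1S,2E,4S,5S,6S,9E)-5,6-epoxy-9-[(TBSO)methyl]-1-[(3R)-3-(TBSO)-4-methylpent-4-en-1-yl]-1,5-dimethylcycloundeca-2,9-dien-4-ol | C=C(C)[C@H](O[Si](C)(C)C(C)(C)C)CC[C@]1(C)/C=C/[C@H](O)[C@]2(C)O[C@H]2CC/C(CO[Si](C)(C)C(C)(C)C)=C\C1
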